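The constants used here come from no measurement, and the outcome is calculated.

The solution in this flask cannot hold the 5.0 × 10⁻⁴ M of Q charged as E, since crystals form above 0.12 mM, so the question is how much of the solid L can draw away.

Q 5.0 × 10⁻⁴ M; L 0.750 mM (fed, over 50 s); J 0.29 µM; Z 0.065 µM; time 80 min

    Q ⇌ E, rate k1*(cs1 - [E]) while solid is left; crystals form when [E] > cs1 (cs1 = 0.12 mM, k1 = 0.0135 s⁻¹)
    E.L + J ⇌ X + J, rate k2*[J]*[E.L] forward; the back reaction follows from the equilibrium constant (k2 = 1.97 × 10⁵ L mol⁻¹ s⁻¹)
    E + L ⇌ E.L (K3 = 1400 L mol⁻¹, k3 = 112 L mol⁻¹ s⁻¹)
    J + Z → J.Z (k4 = 6.04 × 10⁶ L mol⁻¹ s⁻¹)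
    E + L ⇌ X (K5 = 2700 L mol⁻¹, k5 = 41.0 L mol⁻¹ s⁻¹)

- part of the Q that has turned into other species by 80 min (what has only dissolved does not count)
- how much E.L there is at 80 min, in percent of the Q charged

- solid, in amounts per volume of the solution: Q
- at the start none of Q is in solution
- what has only dissolved of Q counts as not reacted
- run time (flask): 80 min

**Time scale.** A forward half-life is the time a species takes to halve by one step, the way back not counted. With the whole charges taken as present, E has 0.14 min towards E.L and 0.38 min towards X, and E.L has 0.20 min towards X at the charged J. Dissolution, with its coefficient k₁, closes half its gap to the solubility in ln(2)/k₁ = 0.856 min. These are far shorter than 80 min, so I reckon this flask at equilibrium, which is thermodynamic control.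

**Bound per free.** At equilibrium [E.L] stands at 1400 L mol⁻¹ times [E][L], and [X] at 2700 L mol⁻¹ times [E][L]. At equilibrium with solid present, [E] equals the solubility 0.12 mM, so each free L carries a constant amount. The bound-to-free ratio g, the L held as E.L and X per free L, is the solubility times the sum of both constants: 0.492.

**Going round.** Taking the whole charge as free gives 0.369 mM bound. Putting that back leaves 0.381 mM free and so 0.187 mM bound. The rounds swing to either side and close on cB/(1+g), where cB is the charge of L: 0.503 mM free and 0.247 mM bound. Dissolved and bound together take 0.367 mM of Q, less than the charge of Q, so 0.133 mM stays solid and the assumption of solid present stands. My reckoning gives conversion 49.5 % and E.L 16.9 %.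

**The forecast.** It gives 49.5 % (47.5 % to 51 %) and 16.9 % (16 % to 18 %), holding that “the system should sit at equilibrium with solid Q still present”. It takes the same route as my reckoning, so their agreement is no check.

**The result.** The flask gives 49.5 % and 16.9 %, with 22.4 % of the catalyst as J.Z and 26.5 % of the Q still solid; after 800 min the answers read 49.5 % and 16.9 %. Its bound L over free L is 0.492, the value of g. The neighbour with 3.0 × 10⁻⁴ M of L is reckoned with the same g: 0.201 mM free and 0.0989 mM bound, so conversion 19.8 % and E.L 6.76 %. That neighbour gives 19.8 % and 6.76 %, with 56.2 % of its Q still solid.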